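Ring C is opened at O1–C2 and at C4–C3. What remains is a salicylaldehyde (ring A, whose hydroxyl oxygen O1 on C8a sits ortho to the formyl carbon C4 on C4a) and an aryl methoxyacetylene (ring B–C2≡C3–OMe). In one flask a rhodium catalyst, held by O1, adds the aldehyde C–H bond across the alkyne to a (Z)-2'-hydroxy-α-methoxychalcone, and a cinchona squaramide then closes ring C by 6-endo oxa-Michael addition of O1 to C2, which sets C2; C3 settles as the trans epimer. The feature used is this ortho O1/C4 pair of ring A, a chelating 1,4-C,O donor. Both catechols travel as diphenylmethylene ketals.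

Key step: step 7

Assumption: which pseudoenantiomeric cinchona squaramide delivers the (2R) configuration cannot be derived safely for this new substrate. The quinidine-derived one (from 9-amino-9-deoxy-epi-quinidine, squaric ester and 3,5-bis(trifluoromethyl)aniline) is written; its quinine-derived pseudoenantiomer is the direct replacement if the sense proves opposite.

Step 1
Reactants: 1 3-methoxycatechol
Product: 2 4-methoxy-2,2-diphenyl-1,3-benzodioxole
Conditions: Ph2CCl2 (1.1 equiv), neat, 160 °C, N2 sweep
Reagents that add atoms: dichlorodiphenylmethane, ClC(Cl)(c1ccccc1)c1ccccc1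
Why: Catechol ketalisation: the vicinal hydroxyls displace both chlorides of the benzylic gem-dichloride in turn, the second substitution closing the five-membered ring.

Step 2
Reactants: 2 4-methoxy-2,2-diphenyl-1,3-benzodioxole
Product: 3 4-iodo-7-methoxy-2,2-diphenyl-1,3-benzodioxole
Conditions: NIS (1.05 equiv), CF3CO2H (10 mol %), MeCN, 0 °C to rt, dark
Reagents that add atoms: N-iodosuccinimide, O=C1CCC(=O)N1I
Why: Electrophilic aromatic iodination should go to C7, para to the methoxy group and ortho to the tied-back ketal oxygen, because the position ortho to methoxy is shielded by the in-plane methyl group and the third position has only one oxygen in a para relation.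

Step 3
Reactants: 3 4-iodo-7-methoxy-2,2-diphenyl-1,3-benzodioxole, 4 2-chloro-1,1-dimethoxyethane
Product: 7 4-methoxy-7-(methoxyethynyl)-2,2-diphenyl-1,3-benzodioxole, via lithium methoxyacetylide 5 (not isolated), via methoxyethynylzinc chloride 6 (not isolated)
Conditions: 4, LiNEt2 (3.1 equiv), THF, 0 °C; ZnCl2 (1.2 equiv), 0 °C; then 3, Pd(PPh3)4 (5 mol %), rt to 45 °C; chromatography on Et3N-deactivated silica
Reagents that add atoms: none
Why: Lithium diethylamide strips methanol and hydrogen chloride from the chloroacetal and deprotonates the resulting methoxyacetylene (the classical alkoxyacetylene synthesis), and after transmetalation to zinc a Negishi coupling under zerovalent palladium joins the alkynyl carbon to the aryl iodide under non-acidic conditions that the ynol ether should survive.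

Step 4
Reactants: 8 3,4,5-trimethoxyphenol
Product: 9 6-hydroxy-2,3,4-trimethoxybenzaldehyde
Conditions: MgCl2, Et3N, (CH2O)n, MeCN, reflux; then aq. HCl
Reagents that add atoms: paraformaldehyde (as formaldehyde), C=O
Why: Magnesium phenoxide-directed ortho-formylation with formaldehyde (Casiraghi–Skattebøl type, a second formaldehyde taking up the hydride) can only reach the two equivalent positions ortho to the hydroxyl, so a single salicylaldehyde is expected.

Step 5
Reactants: 9 6-hydroxy-2,3,4-trimethoxybenzaldehyde
Product: 10 2,3,6-trihydroxy-4-methoxybenzaldehyde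
Conditions: BCl3 (4 equiv), CH2Cl2, −78 °C to rt; degassed water, argon
Reagents that add atoms: none
Why: Lewis acid ether cleavage: boron bound to the formyl oxygen cleaves the ortho methyl ether, the aryloxyboron chloride formed then cleaves its neighbour to a cyclic catechol borate, and the remote 4-methoxy group, which cannot chelate, should stay, as in the corresponding reaction of 2,3,4-trimethoxybenzaldehyde.

Step 6
Reactants: 10 2,3,6-trihydroxy-4-methoxybenzaldehyde
Product: 11 5-hydroxy-7-methoxy-2,2-diphenyl-1,3-benzodioxole-4-carbaldehyde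
Conditions: Ph2CCl2 (1.1 equiv), Ph2O, 170 °C, argon
Reagents that add atoms: dichlorodiphenylmethane, ClC(Cl)(c1ccccc1)c1ccccc1
Why: Catechol ketalisation: only the 2- and 3-hydroxyls are vicinal and can close the five-membered diphenylmethylene ketal, so the 6-hydroxyl (the later O1), hydrogen-bonded to the formyl group, stays free.

Step 7
Reactants: 11 5-hydroxy-7-methoxy-2,2-diphenyl-1,3-benzodioxole-4-carbaldehyde, 7 4-methoxy-7-(methoxyethynyl)-2,2-diphenyl-1,3-benzodioxole
Product: 13 (2R,3R)-3,7-dimethoxy-2-(7-methoxy-2,2-diphenyl-1,3-benzodioxol-4-yl)-5,6-(diphenylmethylenedioxy)-2,3-dihydro-4H-chromen-4-one, via alpha-methoxychalcone 12 (not isolated)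
Conditions: [Rh(cod)Cl]2 (2.5 mol %), Fe(C5H4PPh2)2 (dppf, 5 mol %), Na2CO3 (5 mol %), degassed toluene, 70 °C; then 0 °C, quinidine-derived squaramide (10 mol %)
Reagents that add atoms: none
Why: Proposed new method: monovalent rhodium bound to the phenoxide O1 inserts into the formyl C–H bond of 11, the acyl rhodium hydride adds syn across the alkyne of 7 with hydrogen to C2 and rhodium to the oxygen-bearing C3 (the metal goes alpha to oxygen as in rhodium hydride additions to vinyl ethers, and the methoxy end is the less hindered one), and C–C reductive elimination forms C4–C3 and gives the (Z)-chalcone 12; the closest known reaction type is the rhodium-catalysed tandem hydroacylation and oxa-Michael addition of salicylaldehydes with internal alkynes to trans-2,3-disubstituted chroman-4-ones, which has not been shown for an alkynyl ether or in enantioselective form. Ring C then closes by 6-endo-trig oxa-Michael addition of O1 to C2, helped by the twist of the carbonyl of 12 between its two ortho oxygens. C2 is set by the squaramide, which should hold the α-methoxy enone by two N–H hydrogen bonds and deliver the quinuclidine-bound phenol to one face, as in cinchona-catalysed cyclisations of activated 2'-hydroxychalcones to flavanones. C3 is set by protonation of the enol and amine-mediated equilibration to the diequatorial trans isomer. The step needs regioselective insertion (secured by the alkoxy group and by chelation of the aldehyde), no ring closure before the chiral catalyst is added (only 5 mol % of insoluble carbonate is present at 70 °C) and kinetic control at C2 (low temperature, quench at full conversion).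

Step 8
Reactants: 13 (2R,3R)-3,7-dimethoxy-2-(7-methoxy-2,2-diphenyl-1,3-benzodioxol-4-yl)-5,6-(diphenylmethylenedioxy)-2,3-dihydro-4H-chromen-4-one
Product: 14 (2R,3R)-2-(2,3-dihydroxy-4-methoxyphenyl)-5,6-dihydroxy-3,7-dimethoxy-2,3-dihydro-4H-chromen-4-one (CNP0075602.1)
Conditions: H2 (1 atm), 10% Pd/C, THF–MeOH, rt; work-up under argon
Reagents that add atoms: none
Why: Catalytic hydrogenolysis cleaves the doubly benzylic C–O bonds of both diphenylmethylene ketals to diphenylmethane under neutral conditions, which should leave the base- and acid-sensitive C2 and C3 centres, the C2–O1 bond and the hydrogen-bonded aryl ketone untouched.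

Compound list
1 | 3-methoxycatechol (3-methoxybenzene-1,2-diol) | COc1cccc(O)c1O | starting material
2 | 4-methoxy-2,2-diphenyl-1,3-benzodioxole | COc1cccc2OC(c3ccccc3)(c4ccccc4)Oc12 | intermediate
3 | 4-iodo-7-methoxy-2,2-diphenyl-1,3-benzodioxole | COc1ccc(I)c2OC(c3ccccc3)(c4ccccc4)Oc12 | intermediate
4 | 2-chloro-1,1-dimethoxyethane (chloroacetaldehyde dimethyl acetal) | COC(CCl)OC | starting material
5 | lithium methoxyacetylide | [Li]C#COC | intermediate
6 | (methoxyethynyl)zinc chloride | COC#C[Zn]Cl | intermediate
7 | 4-methoxy-7-(methoxyethynyl)-2,2-diphenyl-1,3-benzodioxole | COC#Cc1ccc(OC)c2OC(c3ccccc3)(c4ccccc4)Oc12 | intermediate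
8 | 3,4,5-trimethoxyphenol | COc1cc(O)cc(OC)c1OC | starting material
9 | 6-hydroxy-2,3,4-trimethoxybenzaldehyde | COc1cc(O)c(C=O)c(OC)c1OC | intermediate
10 | 2,3,6-trihydroxy-4-methoxybenzaldehyde | COc1cc(O)c(C=O)c(O)c1O | intermediate
11 | 5-hydroxy-7-methoxy-2,2-diphenyl-1,3-benzodioxole-4-carbaldehyde | COc1cc(O)c(C=O)c2OC(c3ccccc3)(c4ccccc4)Oc12 | intermediate
12 | (Z)-1-(5-hydroxy-7-methoxy-2,2-diphenyl-1,3-benzodioxol-4-yl)-2-methoxy-3-(7-methoxy-2,2-diphenyl-1,3-benzodioxol-4-yl)prop-2-en-1-one | COc1cc(O)c(C(=O)/C(OC)=C/c2ccc(OC)c3OC(c4ccccc4)(c5ccccc5)Oc23)c6OC(c7ccccc7)(c8ccccc8)Oc16 | intermediate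
13 | (2R,3R)-3,7-dimethoxy-2-(7-methoxy-2,2-diphenyl-1,3-benzodioxol-4-yl)-5,6-(diphenylmethylenedioxy)-2,3-dihydro-4H-chromen-4-one | COc1ccc([C@H]2Oc3cc(OC)c4OC(c5ccccc5)(c6ccccc6)Oc4c3C(=O)[C@@H]2OC)c7OC(c8ccccc8)(c9ccccc9)Oc17 | intermediate
14 | (2R,3R)-2-(2,3-dihydroxy-4-methoxyphenyl)-5,6-dihydroxy-3,7-dimethoxy-2,3-dihydro-4H-chromen-4-one | COc1ccc([C@H]2Oc3cc(OC)c(O)c(O)c3C(=O)[C@@H]2OC)c(O)c1O | target

Total step count: 8. Longest linear sequence: 5 steps (1, 2, 3, 7, 8 or 4, 5, 6, 7, 8).

Steps most likely to fail

Step 7 (proposed new method). The hydride may insert with the opposite regiochemistry, or the phenol O–H may add across the electron-rich alkyne. Ring C may also close outside the control of the chiral catalyst, or C2 may erode by retro-oxa-Michael opening and re-closure. The fallback uses known chemistry only, sets out from 11 and 3 and comes back at 13. Compound 11 is protected (MOMCl, iPr2NEt) as the MOM-protected aldehyde F1, MeMgBr gives the racemic carbinol F2 and Dess–Martin oxidation the acetophenone F3. Compound 3 is converted by iodine–magnesium exchange (iPrMgCl·LiCl) and DMF into the ring B aldehyde F4. Claisen–Schmidt condensation (KOH, EtOH) of F3 and F4 gives the (E)-chalcone F5, so that C2–C3 is made by aldol chemistry and ring C is closed later at O1–C2 alone. Juliá–Colonna epoxidation (poly-L-leucine, urea–H2O2, DBU, THF) should give the (αR,βS)-epoxide F6. HCl in MeOH–THF at 50 °C removes the MOM group and lets the freed phenol open the epoxide at the benzylic carbon with inversion to the (2R,3R)-3-hydroxyflavanone F7. Me3OBF4 with 1,8-bis(dimethylamino)naphthalene in CH2Cl2 methylates the 3-hydroxyl without base-induced ring opening and returns to 13.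

Step 3. The alkoxyacetylide or its zinc derivative may oligomerise or be protonated before coupling, and the ynol ether may be hydrated during isolation. The fallback sets out from 3 and comes back at 7. Iodine–magnesium exchange (iPrMgCl·LiCl) and acylation with N,2-dimethoxy-N-methylacetamide give the α-methoxy ketone F8. KN(SiMe3)2 and PhNTf2 give, through the chelated enolate, the (Z)-enol triflate F9, and KOtBu in THF at −78 °C removes triflate by anti elimination to give 7.

Step 5. Demethylation may stop short or go too far, and the hydroquinone-type triol may be oxidised by air during work-up. The fallback sets out from 9 and comes back at 11, and it never exposes a free hydroquinone. Acetylation (Ac2O, pyridine) gives the aryl acetate F10, BCl3 then carries out the same chelation-driven double demethylation to the catechol acetate F11, Ph2CCl2 closes the ketal acetate F12, and K2CO3 in MeOH removes the acetate to give 11.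

Further compounds
F1 | step 7 | 7-methoxy-5-(methoxymethoxy)-2,2-diphenyl-1,3-benzodioxole-4-carbaldehyde | COCOc1cc(OC)c2OC(c3ccccc3)(c4ccccc4)Oc2c1C=O
F2 | step 7 | 1-[7-methoxy-5-(methoxymethoxy)-2,2-diphenyl-1,3-benzodioxol-4-yl]ethanol (racemic) | COCOc1cc(OC)c2OC(c3ccccc3)(c4ccccc4)Oc2c1C(C)O
F3 | step 7 | 1-[7-methoxy-5-(methoxymethoxy)-2,2-diphenyl-1,3-benzodioxol-4-yl]ethanone | COCOc1cc(OC)c2OC(c3ccccc3)(c4ccccc4)Oc2c1C(C)=O
F4 | step 7 | 7-methoxy-2,2-diphenyl-1,3-benzodioxole-4-carbaldehyde | COc1ccc(C=O)c2OC(c3ccccc3)(c4ccccc4)Oc12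
F5 | step 7 | (E)-1-[7-methoxy-5-(methoxymethoxy)-2,2-diphenyl-1,3-benzodioxol-4-yl]-3-(7-methoxy-2,2-diphenyl-1,3-benzodioxol-4-yl)prop-2-en-1-one | COCOc1cc(OC)c2OC(c3ccccc3)(c4ccccc4)Oc2c1C(=O)/C=C/c5ccc(OC)c6OC(c7ccccc7)(c8ccccc8)Oc56
F6 | step 7 | [7-methoxy-5-(methoxymethoxy)-2,2-diphenyl-1,3-benzodioxol-4-yl][(2R,3S)-3-(7-methoxy-2,2-diphenyl-1,3-benzodioxol-4-yl)oxiran-2-yl]methanone | COCOc1cc(OC)c2OC(c3ccccc3)(c4ccccc4)Oc2c1C(=O)[C@@H]5O[C@H]5c6ccc(OC)c7OC(c8ccccc8)(c9ccccc9)Oc67
F7 | step 7 | (2R,3R)-3-hydroxy-7-methoxy-2-(7-methoxy-2,2-diphenyl-1,3-benzodioxol-4-yl)-5,6-(diphenylmethylenedioxy)-2,3-dihydro-4H-chromen-4-one | COc1ccc([C@H]2Oc3cc(OC)c4OC(c5ccccc5)(c6ccccc6)Oc4c3C(=O)[C@@H]2O)c7OC(c8ccccc8)(c9ccccc9)Oc17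
F8 | step 3 | 2-methoxy-1-(7-methoxy-2,2-diphenyl-1,3-benzodioxol-4-yl)ethanone | COCC(=O)c1ccc(OC)c2OC(c3ccccc3)(c4ccccc4)Oc12
F9 | step 3 | (Z)-2-methoxy-1-(7-methoxy-2,2-diphenyl-1,3-benzodioxol-4-yl)ethenyl trifluoromethanesulfonate | CO/C=C(\OS(=O)(=O)C(F)(F)F)c1ccc(OC)c2OC(c3ccccc3)(c4ccccc4)Oc12
F10 | step 5 | 2-formyl-3,4,5-trimethoxyphenyl acetate | CC(=O)Oc1cc(OC)c(OC)c(OC)c1C=O
F11 | step 5 | 2-formyl-3,4-dihydroxy-5-methoxyphenyl acetate | CC(=O)Oc1cc(OC)c(O)c(O)c1C=O
F12 | step 5 | 4-formyl-7-methoxy-2,2-diphenyl-1,3-benzodioxol-5-yl acetate | CC(=O)Oc1cc(OC)c2OC(c3ccccc3)(c4ccccc4)Oc2c1C=O
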